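## Analysis of the target

Target 14 is a flavone, a 4H-chromen-4-one. Ring A carries hydroxyls at C5 and C7, ring C is the γ-pyranone (O1, C2, C3, C4), and ring B at C2 is a 2',5'-dihydroxy-4'-methoxyphenyl group, a methoxyhydroquinone. C3 carries a prenyl (3-methylbut-2-en-1-yl) group. There is no stereocentre and no alkene geometry to set, so the problems are regiochemistry and functional-group tolerance. The sensitive groups are three:

- the ring-B hydroquinone, which air oxidises to the quinone;
- the trisubstituted prenyl alkene, which acid can hydrate or cyclise onto a neighbouring hydroxyl and which oxidants attack;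
- the electron-rich, phloroglucinol-derived ring A.

The synthesis is hard because the C2=C3 bond is fully substituted, flanked by an ortho-substituted aryl group and a C-prenyl group that must sit on C3 (not on oxygen, C6 or C8) and be linear, not reverse. In addition, ring B has three oxygens to tell apart, two free and one methylated. The strategy rests on O1 and the prenyl-bearing C3 flanking C2: the O1–C2 and C3–C1'' bonds are those that an oxygen nucleophile and an allyl electrophile add across a C2≡C3 triple bond. A prenyl group parked on the future O1 can therefore be handed to C3 in the event that closes ring C. A second useful feature is that the two free hydroxyls of ring B are para to each other and can be stored as a quinone, or one stage earlier as two methyl ethers.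

## Retrosynthetic reasoning

**14 to 11 (no skeletal bond cut).** The ring-A hydroxyls are traced back to methoxymethyl ethers (hydroquinone 13). The para-related C2' and C5' hydroxyls are traced back to the carbonyls of methoxyquinone 12, which comes from the 2,4,5-trimethoxyphenyl ring of flavone 11 by oxidative demethylation. The three ring-B oxygens then need no protecting-group differentiation: only the para pair can become a quinone, and the C4' methoxy group is left as it is. The forward steps must oxidise ring B without touching the prenyl alkene or ring A, reduce the quinone, and remove two acetals without hydrating the alkene.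

**11 to 9 (O1–C2 and C3–C1'' cut).** Both bonds end on the carbons of the C2=C3 double bond, which is read as a former alkyne. In ynone 9 the oxygen that becomes O1 carries the prenyl group, and the group passes from that oxygen to C3, by way of ion pair 10, as the oxygen adds to C2. Cutting here, and not at C2–C1' or C4–C4a, means that ring C, the tetrasubstituted C2=C3 bond and the C-prenyl group all come from one isomerisation with no reagent-derived atoms. The forward reaction has to close 6-endo, not 5-exo, and deliver the prenyl group through its CH2 terminus.

**9 to 4 and 7 (C4–C3 cut).** One oxidation level back from 9 is propargylic alcohol 8, the adduct of aldehyde 4 and lithium acetylide 7. This is the most convergent cut, since it separates ring A with all its oxygens from ring B. The carbinol stereocentre formed in the addition does not matter, because the oxidation removes it.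

**7 to 5.** Acetylide 7 comes from terminal alkyne 6 by deprotonation, and 6 comes from 2,4,5-trimethoxybenzaldehyde 5 by one-carbon homologation of the formyl group. Aldehyde 5 is a cheap chemical that already has the ring-B oxygenation pattern.

**4 to 1.** Aldehyde 4 is cut at the O–CH2 bond of its prenyl ether to give phenol 2 and prenyl bromide 3. Removing the two acetals of 2 leads to 2,4,6-trihydroxybenzaldehyde 1. Because 1 is symmetric, the only selectivity needed is to leave one ortho hydroxyl free, and its hydrogen bond to the formyl group provides that. The spared hydroxyl is the one that must carry the prenyl group and later become O1.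

## Alternatives that were turned down

**Alternative 1: three-component coupling on a preformed chromone.**
- Disconnection: C2–C1' and C3–C1'', back to 5,7-bis(methoxymethoxy)chromen-4-one A1, (2,4,5-trimethoxyphenyl)magnesium bromide A2 and prenyl bromide 3.
- Forward key step: A2 would add to C2 of A1 (CuBr·SMe2 cat., Me3SiCl). The silyl enol ether would be returned to the lithium enolate with MeLi in the same flask, and alkylation with 3 would give the trans-2,3-disubstituted chromanone A3 as a racemate.
- For: each elementary event (conjugate arylation of a chromone, enolate regeneration, allylation anti to the new C2 aryl group) has close analogy, so this key step is less speculative than the chosen one. The three pieces can be varied independently.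
- Against: A3 is at the flavanone oxidation level. C2–C3 must then be dehydrogenated in a molecule holding a prenyl alkene and a very electron-rich ring B, and 3-alkylflavanones respond poorly to the usual quinone- or iodine-based reagents. The enolate has the ring oxygen β to the carbanion and can open ring C by E1cB loss of that oxygen before it is alkylated. Two stereocentres are set only to be erased, and A1 itself takes about three steps.
- Comparison: Alternative 1 is stronger on precedent and modularity. It is one redox step longer after the key step and places its least predictable operation late. The chosen isomerisation forms C2=C3 directly at the flavone level, passes through no ring-opening enolate and consumes no reagent.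

**Alternative 2: thermal pyranone annulation of phloroglucinol.**
- Disconnection: C4–C4a and O1–C2, back to phloroglucinol A4 and the α-prenyl aroylacetate A5, ethyl 5-methyl-2-(2,4,5-trimethoxybenzoyl)hex-4-enoate.
- Forward key step: the two are heated without solvent at about 240 °C. C-acylation of A4 by the ester and condensation of a phenolic oxygen with the ketone, with loss of ethanol and water, would give the 5,7-dihydroxyflavone A6.
- For: it is the shortest route, with A5 available in two steps and no protecting groups before ring closure. A4 is symmetric, so ring A raises no regiochemical question, and the prenyl group already sits on the carbon that becomes C3.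
- Against: a β-keto ester carrying a trisubstituted alkene must survive 240 °C, where ketonic cleavage, decarboxylation and ene-type cyclisation of the enol onto the alkene are open. α-Substituted keto esters are the least reactive partners in this condensation. The reverse orientation of the components (the Pechmann mode) would give an isomeric coumarin skeleton, which the reactants do not exclude. A6 would meet the ring-B oxidation with two unprotected phenols on ring A, or need two more steps to protect them.
- Comparison: Alternative 2 is stronger on step count, by about two steps. The chosen route offers a ring closure at 60 °C under neutral conditions, a C4–C4a bond that exists before the key step so only the chromone connectivity can form, and an acetal-protected ring A when the oxidant arrives.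

**Alternative 3: trifluorobenzoyl acylation and fluoride displacement.**
- Disconnection: C3–C4 and O1–C8a, back to ketone A7, 5-methyl-1-(2,4,5-trimethoxyphenyl)hex-4-en-1-one, and 2,4,6-trifluorobenzoyl chloride A8. A7 already holds the prenyl group on its α-carbon, and the fluorines at C5 and C7 stand in for hydroxyls.
- Forward key step: the lithium enolate of A7 (LiN(SiMe3)2) would be C-acylated by A8. The enolate oxygen of the resulting 1,3-diketone would displace an ortho fluoride by addition–elimination, closing ring C to the difluoroflavone A9.
- For: ring closure by intramolecular fluoride displacement is dependable and irreversible, the position of the prenyl group is fixed by construction, and no protecting groups are needed to this point. On reliability of the ring-forming step this alternative is stronger than the chosen one.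
- Against: enolate acylation by an acid chloride competes at oxygen. More seriously, two further substitutions by an oxygen nucleophile are needed on a chromone whose C2 is itself electrophilic. The alkyl groups brought in must then be removed without hydrogenolysis (prenyl alkene) and without boron trihalides (ring-B methyl ethers).
- Comparison: Alternative 3 trades an uncertain key step for a longer, awkward end game of about four steps between A9 and the ring-B unmasking. The chosen route has all oxygens of rings A and C in place, at the right oxidation level and under acetal protection, before the key step.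

Key step: step 6

Assumption: in step 7 the two quinone carbonyl oxygens are taken to come from water (attack at the methoxy-bearing carbons of the arene radical cation, methanol leaving), as is usual for this class of oxidation; the atom bookkeeping follows that.

## Route

Step 1
Reactants: 1 2,4,6-trihydroxybenzaldehyde
Product: 2 2-hydroxy-4,6-bis(methoxymethoxy)benzaldehyde
Conditions: MOMCl (2.2 equiv), i-Pr2NEt, CH2Cl2, 0 °C to rt
Reagents that add atoms: chloromethyl methyl ether (MOMCl), COCCl
Why: O-alkylation of the two more nucleophilic phenols with an α-chloro ether (Williamson-type acetal formation); once one ortho hydroxyl is alkylated the other is locked in a hydrogen bond to the formyl oxygen and is the least reactive, so two equivalents should stop at the bis-acetal, as is usual for 2-hydroxyaryl carbonyl compounds.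

Step 2
Reactants: 2 2-hydroxy-4,6-bis(methoxymethoxy)benzaldehyde; 3 prenyl bromide (1-bromo-3-methylbut-2-ene)
Product: 4 2,4-bis(methoxymethoxy)-6-[(3-methylbut-2-en-1-yl)oxy]benzaldehyde
Conditions: K2CO3, DMF, rt
Reagents that add atoms: none
Why: Williamson ether synthesis; the carbonate deprotonates the chelated phenol in the dipolar aprotic solvent and the phenoxide oxygen attacks the primary allylic bromide at CH2 (SN2), giving the linear O-prenyl ether, while the acetals and the aldehyde are inert.

Step 3
Reactants: 5 2,4,5-trimethoxybenzaldehyde
Product: 6 1-ethynyl-2,4,5-trimethoxybenzene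
Conditions: dimethyl (1-diazo-2-oxopropyl)phosphonate, K2CO3, MeOH, rt
Reagents that add atoms: dimethyl (1-diazo-2-oxopropyl)phosphonate, COP(=O)(OC)C(=[N+]=[N-])C(C)=O
Why: Seyferth–Gilbert homologation in its Ohira–Bestmann form; methanolysis of the acetyl group frees the diazomethylphosphonate anion, which adds to the aldehyde, loses dimethyl phosphate and N2 and rearranges by 1,2-hydride shift to the terminal alkyne. Non-enolisable aryl aldehydes, electron-rich ones included, are standard substrates.

Step 4
Reactants: 6 1-ethynyl-2,4,5-trimethoxybenzene; 4 2,4-bis(methoxymethoxy)-6-[(3-methylbut-2-en-1-yl)oxy]benzaldehyde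
Product: 8 1-[2,4-bis(methoxymethoxy)-6-[(3-methylbut-2-en-1-yl)oxy]phenyl]-3-(2,4,5-trimethoxyphenyl)prop-2-yn-1-ol (racemic), via lithium (2,4,5-trimethoxyphenyl)acetylide 7 (not isolated)
Conditions: n-BuLi, THF, −78 °C; then 4, −78 to 0 °C; aq. NH4Cl
Reagents that add atoms: none
Why: Deprotonation of the terminal alkyne, far more acidic than any ring C–H, and 1,2-addition of the lithium acetylide to the non-enolisable aldehyde. The carbinol stereocentre forms as a racemate and is removed in step 5, so no control is needed; ethers and acetals are inert to the acetylide at low temperature.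

Step 5
Reactants: 8 1-[2,4-bis(methoxymethoxy)-6-[(3-methylbut-2-en-1-yl)oxy]phenyl]-3-(2,4,5-trimethoxyphenyl)prop-2-yn-1-ol
Product: 9 1-[2,4-bis(methoxymethoxy)-6-[(3-methylbut-2-en-1-yl)oxy]phenyl]-3-(2,4,5-trimethoxyphenyl)prop-2-yn-1-one
Conditions: MnO2 (activated, excess), CH2Cl2, rt
Reagents that add atoms: none
Why: Oxidation of a doubly activated (benzylic and propargylic) secondary alcohol with activated MnO2, a neutral heterogeneous oxidant that leaves the prenyl ether, the acetals and the electron-rich arenes alone.

Step 6
Reactants: 9 1-[2,4-bis(methoxymethoxy)-6-[(3-methylbut-2-en-1-yl)oxy]phenyl]-3-(2,4,5-trimethoxyphenyl)prop-2-yn-1-one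
Product: 11 5,7-bis(methoxymethoxy)-3-(3-methylbut-2-en-1-yl)-2-(2,4,5-trimethoxyphenyl)-4H-chromen-4-one, via prenylpalladium phenoxide ion pair 10 (not isolated)
Conditions: Pd(PPh3)4 (5–10 mol %), THF (dry, degassed), 60 °C, Ar
Reagents that add atoms: none
Why: Proposed new method: zerovalent palladium should ionise the allylic C–O bond of 9, the ortho-acyl phenoxide being a good leaving group, to give ion pair 10 of a cationic divalent prenylpalladium complex and the phenoxide. The phenoxide oxygen then adds to the alkyne carbon β to the carbonyl (the future C2), either directly as an oxa-Michael addition or anti to palladium once the cation has coordinated the alkyne, forming O1–C2 and leaving C3 as a vinyl anion equivalent paired with or bound to the prenylpalladium fragment; reductive elimination, or attack of C3 on the prenyl ligand, then forms C3–C1'' and returns zerovalent palladium. The closest known reaction type is the zerovalent-palladium isomerisation of 2-alkynylphenyl allyl ethers to 2-substituted 3-allylbenzofurans, a 5-endo-dig closure with oxygen-to-carbon allyl transfer; the six-membered ynone case is the untested part. Ring C closes in the 6-endo-dig mode and no stereocentre is formed. The step needs 6-endo over 5-exo closure (the aurone mode), which the ynone polarisation should secure by making C2 the electrophilic carbon and placing the developing charge or the metal at C3 next to the carbonyl, helped by the aprotic medium, which withholds the proton that the 5-exo path requires. It needs linear over reverse prenylation, which C–C bond formation at the unsubstituted CH2 terminus of the prenyl ligand should secure, the other terminus being tertiary and facing a fully substituted C3. It needs C- over O-prenylation, which corrects itself because return of the prenyl group to oxygen only regenerates 9. The main threat is loss of a β-hydrogen from the prenyl ligand as isoprene with protonation at C3, which is why base, protic solvent and high temperature are left out.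

Step 7
Reactants: 11 5,7-bis(methoxymethoxy)-3-(3-methylbut-2-en-1-yl)-2-(2,4,5-trimethoxyphenyl)-4H-chromen-4-one
Product: 12 2-[5,7-bis(methoxymethoxy)-3-(3-methylbut-2-en-1-yl)-4-oxo-4H-chromen-2-yl]-5-methoxycyclohexa-2,5-diene-1,4-dione
Conditions: (NH4)2Ce(NO3)6 (2.5 equiv), MeCN/H2O, 0 °C, short contact time
Reagents that add atoms: water, O
Why: Oxidative demethylation of a para-dimethoxyarene by a one-electron oxidant (tetravalent cerium): ring B, the most electron-rich arene, forms the radical cation, water attacks the para-related C2' and C5' and methanol leaves, so the 1,4-quinone forms with the C4' methoxy group kept as a vinylogous ester. Ring A is deactivated by the pyranone carbonyl and the trisubstituted alkene is harder to oxidise, as in the usual cerium-mediated preparation of prenylated quinones; short contact at 0 °C should spare the acetals.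

Step 8
Reactants: 12 2-[5,7-bis(methoxymethoxy)-3-(3-methylbut-2-en-1-yl)-4-oxo-4H-chromen-2-yl]-5-methoxycyclohexa-2,5-diene-1,4-dione
Product: 14 2-(2,5-dihydroxy-4-methoxyphenyl)-5,7-dihydroxy-3-(3-methylbut-2-en-1-yl)-4H-chromen-4-one (the target), via 5,7-bis(methoxymethoxy) hydroquinone 13 (not isolated)
Conditions: Na2S2O4, EtOAc/H2O, rt, Ar; then 3 M aq. HCl, MeOH, 40 °C, Ar
Reagents that add atoms: none
Why: Two-electron reduction of the quinone by dithionite gives hydroquinone 13, and acid-catalysed transacetalisation in methanol then removes both methoxymethyl groups as dimethoxymethane. Reduction comes first because HCl and methanol add to quinones; the acid is kept dilute and only warm so that the prenyl alkene is not hydrated or cyclised, and argon protects the hydroquinone.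

## Compound list

1 | 2,4,6-trihydroxybenzaldehyde | O=Cc1c(O)cc(O)cc1O | starting material
2 | 2-hydroxy-4,6-bis(methoxymethoxy)benzaldehyde | COCOc1cc(O)c(C=O)c(OCOC)c1 | intermediate
3 | prenyl bromide (1-bromo-3-methylbut-2-ene) | CC(C)=CCBr | starting material
4 | 2,4-bis(methoxymethoxy)-6-[(3-methylbut-2-en-1-yl)oxy]benzaldehyde | COCOc1cc(OCOC)c(C=O)c(OCC=C(C)C)c1 | intermediate
5 | 2,4,5-trimethoxybenzaldehyde | COc1cc(OC)c(C=O)cc1OC | starting material
6 | 1-ethynyl-2,4,5-trimethoxybenzene | C#Cc1cc(OC)c(OC)cc1OC | intermediate
7 | lithium (2,4,5-trimethoxyphenyl)acetylide (formed in the flask, not isolated) | [Li]C#Cc1cc(OC)c(OC)cc1OC | intermediate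
8 | 1-[2,4-bis(methoxymethoxy)-6-[(3-methylbut-2-en-1-yl)oxy]phenyl]-3-(2,4,5-trimethoxyphenyl)prop-2-yn-1-ol (racemic) | COCOc1cc(OCOC)c(C(O)C#Cc2cc(OC)c(OC)cc2OC)c(OCC=C(C)C)c1 | intermediate
9 | 1-[2,4-bis(methoxymethoxy)-6-[(3-methylbut-2-en-1-yl)oxy]phenyl]-3-(2,4,5-trimethoxyphenyl)prop-2-yn-1-one | COCOc1cc(OCOC)c(C(=O)C#Cc2cc(OC)c(OC)cc2OC)c(OCC=C(C)C)c1 | intermediate
10 | ion pair of the (3-methylbut-2-enyl)bis(triphenylphosphine)palladium cation (divalent palladium) and 3,5-bis(methoxymethoxy)-2-[3-(2,4,5-trimethoxyphenyl)prop-2-ynoyl]phenoxide (formed in the flask, not isolated; the η3 prenyl ligand is drawn η1) | COCOc1cc(OCOC)c(C(=O)C#Cc2cc(OC)c(OC)cc2OC)c([O-])c1.CC(C)=CC[Pd-]([P+](c1ccccc1)(c1ccccc1)c1ccccc1)[P+](c1ccccc1)(c1ccccc1)c1ccccc1 | intermediate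
11 | 5,7-bis(methoxymethoxy)-3-(3-methylbut-2-en-1-yl)-2-(2,4,5-trimethoxyphenyl)-4H-chromen-4-one | COc1cc(OC)c(-c2oc3cc(OCOC)cc(OCOC)c3c(=O)c2CC=C(C)C)cc1OC | intermediate
12 | 2-[5,7-bis(methoxymethoxy)-3-(3-methylbut-2-en-1-yl)-4-oxo-4H-chromen-2-yl]-5-methoxycyclohexa-2,5-diene-1,4-dione | COC1=CC(=O)C(-c2oc3cc(OCOC)cc(OCOC)c3c(=O)c2CC=C(C)C)=CC1=O | intermediate
13 | 2-(2,5-dihydroxy-4-methoxyphenyl)-5,7-bis(methoxymethoxy)-3-(3-methylbut-2-en-1-yl)-4H-chromen-4-one (formed in the flask, not isolated) | COc1cc(O)c(-c2oc3cc(OCOC)cc(OCOC)c3c(=O)c2CC=C(C)C)cc1O | intermediate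
14 | 2-(2,5-dihydroxy-4-methoxyphenyl)-5,7-dihydroxy-3-(3-methylbut-2-en-1-yl)-4H-chromen-4-one | COc1cc(O)c(-c2oc3cc(O)cc(O)c3c(=O)c2CC=C(C)C)cc1O | target

## Step count and least certain steps

Total: 8 steps. Longest linear sequence: 7 steps (steps 1, 2, 4, 5, 6, 7, 8, from 1 to 14); alkyne 6 joins after one step from 5.

**Step 6 (key step, new method).** The most likely failure is ring closure without prenyl transfer: the prenylpalladium cation loses a β-hydrogen as isoprene and C3 is protonated. Other risks are slow ionisation of the hindered trisubstituted allyl ether and bond formation at the tertiary terminus (reverse prenylation). The fallback uses known reactions only, brings in the prenyl group after ring C is closed, sets out from 2 and 6 and returns at 11.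
- Phenol 2 is converted to its sodium phenoxide (NaH, THF) and treated with acetylide 7, made from 6 as in step 4, to give 1-[2-hydroxy-4,6-bis(methoxymethoxy)phenyl]-3-(2,4,5-trimethoxyphenyl)prop-2-yn-1-ol F1.
- MnO2 oxidises this to the chelated hydroxy ynone 1-[2-hydroxy-4,6-bis(methoxymethoxy)phenyl]-3-(2,4,5-trimethoxyphenyl)prop-2-yn-1-one F2.
- Et2NH in EtOH adds to the ynone and the phenol then displaces the amine from the same carbon, which can only give the six-membered ring, 5,7-bis(methoxymethoxy)-2-(2,4,5-trimethoxyphenyl)-4H-chromen-4-one F3.
- LiN(i-Pr)2 in THF at −78 °C removes the C3 hydrogen to give 3-lithio-5,7-bis(methoxymethoxy)-2-(2,4,5-trimethoxyphenyl)-4H-chromen-4-one F4, which is alkylated by 3 with catalytic CuBr·SMe2 to give 11.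
- This takes as many operations as steps 2, 4, 5 and 6 and uses no palladium, so it is independent of every elementary step of the key reaction.

**Step 7.** The most likely failure is over-oxidation: attack on the prenyl alkene, or on ring A after the strongly acidic medium has removed an acetal. The fallback avoids the oxidation by carrying the two hydroquinone oxygens of ring B as methoxymethyl ethers from the start; it sets out from 4 and returns at 14.
- 2-Hydroxy-4-methoxybenzaldehyde F5 is hydroxylated para to the phenol (Elbs oxidation, K2S2O8, aq. NaOH, then acid) to 2,5-dihydroxy-4-methoxybenzaldehyde F6.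
- Protection as in step 1 gives 4-methoxy-2,5-bis(methoxymethoxy)benzaldehyde F7, and homologation as in step 3 gives 1-ethynyl-4-methoxy-2,5-bis(methoxymethoxy)benzene F8.
- Deprotonation with n-BuLi gives lithium [4-methoxy-2,5-bis(methoxymethoxy)phenyl]acetylide F9, which adds to 4 to give 1-[2,4-bis(methoxymethoxy)-6-[(3-methylbut-2-en-1-yl)oxy]phenyl]-3-[4-methoxy-2,5-bis(methoxymethoxy)phenyl]prop-2-yn-1-ol F10.
- MnO2 gives 1-[2,4-bis(methoxymethoxy)-6-[(3-methylbut-2-en-1-yl)oxy]phenyl]-3-[4-methoxy-2,5-bis(methoxymethoxy)phenyl]prop-2-yn-1-one F11.
- The isomerisation of step 6, through the corresponding prenylpalladium phenoxide ion pair F12, gives 2-[4-methoxy-2,5-bis(methoxymethoxy)phenyl]-5,7-bis(methoxymethoxy)-3-(3-methylbut-2-en-1-yl)-4H-chromen-4-one F13.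
- One treatment with dilute HCl in MeOH removes all four acetals and gives 14.
- The price is a less accessible ring-B aldehyde and a low-yielding hydroxylation at the start.

**Step 8.** The most likely failure is acid-promoted addition of methanol or of the neighbouring C2' hydroxyl to the prenyl alkene while the slower C7 acetal is still being cleaved, together with re-oxidation of the hydroquinone by adventitious air. The fallback changes the order of events so that the acid step comes before ring B is unmasked and the last operation is neutral; it sets out from 11 and returns at 14.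
- Dilute HCl in MeOH converts 11 to 5,7-dihydroxy-3-(3-methylbut-2-en-1-yl)-2-(2,4,5-trimethoxyphenyl)-4H-chromen-4-one F14, in which no hydroxyl is near the alkene.
- (NH4)2Ce(NO3)6 oxidises ring B to 2-[5,7-dihydroxy-3-(3-methylbut-2-en-1-yl)-4-oxo-4H-chromen-2-yl]-5-methoxycyclohexa-2,5-diene-1,4-dione F15. The C5 hydroxyl is chelated and the C7 hydroxyl is conjugated to the carbonyl, which makes ring A harder to oxidise than a simple phenol.
- Na2S2O4 then gives 14.

**Step 1.** The most likely failure is over- and under-alkylation to mixtures of mono-, bis- and tris-acetals, since the selectivity rests only on a hydrogen bond. The fallback replaces selective protection by exhaustive protection and selective deprotection; it sets out from 1 and returns at 2.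
- NaH and excess MOMCl in DMF give 2,4,6-tris(methoxymethoxy)benzaldehyde F16.
- One equivalent of HCl in MeOH at 0 °C removes one of the two equivalent ortho acetals, whose cleavage is assisted by the formyl group, and should stop at 2 because the freed hydroxyl is then chelated.

## Further compounds

F1 | step 6 | 1-[2-hydroxy-4,6-bis(methoxymethoxy)phenyl]-3-(2,4,5-trimethoxyphenyl)prop-2-yn-1-ol (racemic) | COCOc1cc(O)c(C(O)C#Cc2cc(OC)c(OC)cc2OC)c(OCOC)c1
F2 | step 6 | 1-[2-hydroxy-4,6-bis(methoxymethoxy)phenyl]-3-(2,4,5-trimethoxyphenyl)prop-2-yn-1-one | COCOc1cc(O)c(C(=O)C#Cc2cc(OC)c(OC)cc2OC)c(OCOC)c1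
F3 | step 6 | 5,7-bis(methoxymethoxy)-2-(2,4,5-trimethoxyphenyl)-4H-chromen-4-one | COc1cc(OC)c(-c2cc(=O)c3c(OCOC)cc(OCOC)cc3o2)cc1OC
F4 | step 6 | 3-lithio-5,7-bis(methoxymethoxy)-2-(2,4,5-trimethoxyphenyl)-4H-chromen-4-one | COc1cc(OC)c(-c2oc3cc(OCOC)cc(OCOC)c3c(=O)c2[Li])cc1OC
F5 | step 7 | 2-hydroxy-4-methoxybenzaldehyde | COc1ccc(C=O)c(O)c1
F6 | step 7 | 2,5-dihydroxy-4-methoxybenzaldehyde | COc1cc(O)c(C=O)cc1O
F7 | step 7 | 4-methoxy-2,5-bis(methoxymethoxy)benzaldehyde | COc1cc(OCOC)c(C=O)cc1OCOC
F8 | step 7 | 1-ethynyl-4-methoxy-2,5-bis(methoxymethoxy)benzene | COc1cc(OCOC)c(C#C)cc1OCOC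
F9 | step 7 | lithium [4-methoxy-2,5-bis(methoxymethoxy)phenyl]acetylide | COc1cc(OCOC)c(C#C[Li])cc1OCOC
F10 | step 7 | 1-[2,4-bis(methoxymethoxy)-6-[(3-methylbut-2-en-1-yl)oxy]phenyl]-3-[4-methoxy-2,5-bis(methoxymethoxy)phenyl]prop-2-yn-1-ol (racemic) | COCOc1cc(OCOC)c(C(O)C#Cc2cc(OCOC)c(OC)cc2OCOC)c(OCC=C(C)C)c1
F11 | step 7 | 1-[2,4-bis(methoxymethoxy)-6-[(3-methylbut-2-en-1-yl)oxy]phenyl]-3-[4-methoxy-2,5-bis(methoxymethoxy)phenyl]prop-2-yn-1-one | COCOc1cc(OCOC)c(C(=O)C#Cc2cc(OCOC)c(OC)cc2OCOC)c(OCC=C(C)C)c1
F12 | step 7 | ion pair of the (3-methylbut-2-enyl)bis(triphenylphosphine)palladium cation (divalent palladium) and 3,5-bis(methoxymethoxy)-2-[3-[4-methoxy-2,5-bis(methoxymethoxy)phenyl]prop-2-ynoyl]phenoxide (prenyl ligand drawn η1) | COCOc1cc(OCOC)c(C(=O)C#Cc2cc(OCOC)c(OC)cc2OCOC)c([O-])c1.CC(C)=CC[Pd-]([P+](c1ccccc1)(c1ccccc1)c1ccccc1)[P+](c1ccccc1)(c1ccccc1)c1ccccc1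
F13 | step 7 | 2-[4-methoxy-2,5-bis(methoxymethoxy)phenyl]-5,7-bis(methoxymethoxy)-3-(3-methylbut-2-en-1-yl)-4H-chromen-4-one | COCOc1cc(OC)c(OCOC)cc1-c1oc2cc(OCOC)cc(OCOC)c2c(=O)c1CC=C(C)C
F14 | step 8 | 5,7-dihydroxy-3-(3-methylbut-2-en-1-yl)-2-(2,4,5-trimethoxyphenyl)-4H-chromen-4-one | COc1cc(OC)c(-c2oc3cc(O)cc(O)c3c(=O)c2CC=C(C)C)cc1OC
F15 | step 8 | 2-[5,7-dihydroxy-3-(3-methylbut-2-en-1-yl)-4-oxo-4H-chromen-2-yl]-5-methoxycyclohexa-2,5-diene-1,4-dione | COC1=CC(=O)C(-c2oc3cc(O)cc(O)c3c(=O)c2CC=C(C)C)=CC1=O
F16 | step 1 | 2,4,6-tris(methoxymethoxy)benzaldehyde | O=Cc1c(OCOC)cc(OCOC)cc1OCOC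
A1 | alternative 1 | 5,7-bis(methoxymethoxy)-4H-chromen-4-one | O=c1ccoc2cc(OCOC)cc(OCOC)c12
A2 | alternative 1 | (2,4,5-trimethoxyphenyl)magnesium bromide | COc1cc(OC)c([Mg]Br)cc1OC
A3 | alternative 1 | trans-5,7-bis(methoxymethoxy)-3-(3-methylbut-2-en-1-yl)-2-(2,4,5-trimethoxyphenyl)chroman-4-one (racemic, one enantiomer drawn) | COc1cc(OC)c([C@@H]2Oc3cc(OCOC)cc(OCOC)c3C(=O)[C@H]2CC=C(C)C)cc1OC
A4 | alternative 2 | phloroglucinol (benzene-1,3,5-triol) | Oc1cc(O)cc(O)c1
A5 | alternative 2 | ethyl 5-methyl-2-(2,4,5-trimethoxybenzoyl)hex-4-enoate (racemic) | CCOC(=O)C(CC=C(C)C)C(=O)c1cc(OC)c(OC)cc1OC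
A6 | alternative 2 | 5,7-dihydroxy-3-(3-methylbut-2-en-1-yl)-2-(2,4,5-trimethoxyphenyl)-4H-chromen-4-one | COc1cc(OC)c(-c2oc3cc(O)cc(O)c3c(=O)c2CC=C(C)C)cc1OC
A7 | alternative 3 | 5-methyl-1-(2,4,5-trimethoxyphenyl)hex-4-en-1-one | COc1cc(OC)c(C(=O)CCC=C(C)C)cc1OC
A8 | alternative 3 | 2,4,6-trifluorobenzoyl chloride | O=C(Cl)c1c(F)cc(F)cc1F
A9 | alternative 3 | 5,7-difluoro-3-(3-methylbut-2-en-1-yl)-2-(2,4,5-trimethoxyphenyl)-4H-chromen-4-one | COc1cc(OC)c(-c2oc3cc(F)cc(F)c3c(=O)c2CC=C(C)C)cc1OC
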